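**Strategy.** The route cuts ring D at C15–C16 and ring B at C6–C8 in one stroke. An A/C-ring enol triflate carrying an exocyclic C8=C15 methylene and an axial ethynyl group at C13 is closed by a palladium-catalysed domino reaction: the C6 alkenylpalladium adds 5-exo to C8, and the neopentyl C15–palladium species, which lacks β-hydrogens, adds 5-exo-dig to the alkyne; formate then delivers the C16=C17 methylene. The step exploits the quaternary C8 common to rings B, C and D and the 1,3-diaxial C8/C13 bridge of the bicyclo[3.2.1]octane. A temporary C20–O12 lactone locks ring C and stores the aldehyde.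

Key step: step 16

Remark: gibberellane numbering (C1–C20) is used throughout; the target is drawn as the open 12-hydroxy 20-aldehyde, which is expected to equilibrate with its 20,12-lactol.

Step 1
Reactants: 1 4-methoxybenzyl alcohol
Product: 2 (4-methoxycyclohexa-1,4-dien-1-yl)methanol
Conditions: Li, liquid NH3, t-BuOH, THF, −78 °C; NH4Cl
Reagents that add atoms: none
Why: Birch reduction of the anisole ring (as its lithium alkoxide, which suppresses benzylic C–O cleavage) should give the 1-methoxy-4-alkyl-1,4-diene, so the enol ether double bond sits at the future C12=C13 and the allylic alcohol at C8/C15.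

Step 2
Reactants: 3 methyl 5-methoxy-3-oxopentanoate; 4 (E)-4,4-dimethoxybut-2-enal
Product: 5 Michael adduct (methyl (3S)-3-(dimethoxymethyl)-2-(3-methoxypropanoyl)-5-oxopentanoate)
Conditions: (R)-2-[diphenyl(trimethylsilyloxy)methyl]pyrrolidine (10 mol %), benzoic acid (10 mol %), toluene, 0 °C to rt
Reagents that add atoms: none
Why: Iminium-activated organocatalytic Michael addition of the β-keto ester, in which the diphenyl(silyloxy)methyl group shields one face of the iminium ion so that C4 adds to a single face of C5 (3S in 5), the only stereocentre fixed here.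

Step 3
Reactants: 5 Michael adduct
Product: 8 ring A keto aldehyde (methyl (1S,2S,3R)-2-(dimethoxymethyl)-3-formyl-1-methyl-6-oxocyclohexane-1-carboxylate), via vinyl ketone 6 (not isolated), via cyclised keto ester 7 (not isolated)
Conditions: Cs2CO3, MeCN, 0 °C to rt; then MeI, rt
Reagents that add atoms: iodomethane, CI
Why: β-Elimination of methanol unmasks a Nazarov-type vinyl ketone, the aldehyde enolate closes ring A by intramolecular 6-endo Michael addition (C10 equilibrating to the trans isomer), and the β-keto ester enolate is then C-methylated anti to the adjacent C5 dimethoxymethyl group, which puts the C4 ester cis and the C4 methyl trans to that group.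

Step 4
Reactants: 8 ring A keto aldehyde
Product: 9 ring A keto acid ((1R,2S,3S)-2-(dimethoxymethyl)-3-(methoxycarbonyl)-3-methyl-4-oxocyclohexane-1-carboxylic acid)
Conditions: NaClO2, NaH2PO4, 2-methyl-2-butene, t-BuOH/H2O, 0 °C
Reagents that add atoms: sodium chlorite, [Na+].[O-]Cl=O
Why: Pinnick oxidation converts the aldehyde to the acid without touching the non-enolisable β-keto ester or the acetal.

Step 5
Reactants: 9 ring A keto acid; 2 (4-methoxycyclohexa-1,4-dien-1-yl)methanol
Product: 10 dienylmethyl ester
Conditions: 1-ethyl-3-(3-dimethylaminopropyl)carbodiimide hydrochloride, 4-(dimethylamino)pyridine, CH2Cl2, 0 °C to rt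
Reagents that add atoms: none
Why: Steglich-type carbodiimide esterification joins the two fragments under non-acidic conditions that spare the enol ether and the acetal; no stereocentre is formed.

Step 6
Reactants: 10 dienylmethyl ester
Product: 11 3-hydroxy ester
Conditions: LiBH(s-Bu)3, THF, −78 °C; aq. NH4Cl
Reagents that add atoms: none
Why: Ketone reduction with a bulky trialkylborohydride, which attacks C3 along the equatorial trajectory and should give the axial alcohol, trans to the axial C4 ester and cis to the C4 methyl group (the C3 configuration of the target), while the esters are left alone.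

Step 7
Reactants: 11 3-hydroxy ester
Product: 12 silyl ether ester
Conditions: t-BuMe2SiOTf, 2,6-lutidine, CH2Cl2, 0 °C
Reagents that add atoms: tert-butyldimethylsilyl trifluoromethanesulfonate, CC(C)(C)[Si](C)(C)OS(=O)(=O)C(F)(F)F
Why: Silylation of the hindered alcohol protects the β-hydroxy ester against retro-aldol cleavage under the strong base of the next step.

Step 8
Reactants: 12 silyl ether ester
Product: 14 rearranged acid, via silyl ketene acetal 13 (not isolated)
Conditions: LiN(i-Pr)2, THF/DMPU (4:1), −78 °C; Me3SiCl; −78 to 50 °C; then MeOH/aq. NaHCO3, pH 5 buffer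
Reagents that add atoms: none
Why: Ireland–Claisen rearrangement in which enolisation in the presence of DMPU places the silyloxy group cis to the branched C5 arm, and a chair transition state delivers the allyl unit to the face of the ketene acetal anti to the C5 side chain (C9 equatorial, C20 axial on ring A), so that C10 and C9 are set together and the double bond moves to the exocyclic C8=C15 position.

Step 9
Reactants: 14 rearranged acid
Product: 15 selanyl keto acid
Conditions: PhSeCl (1.0 equiv), pyridine, CH2Cl2, −78 °C; then H2O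
Reagents that add atoms: benzeneselenenyl chloride, Cl[Se]c1ccccc1; water, O
Why: Electrophilic selenenylation of the methyl enol ether, which is far more nucleophilic than the exocyclic methylene, occurs regiospecifically at C13, and hydrolysis of the oxocarbenium ion leaves the C12 ketone; the C13 configuration is immaterial.

Step 10
Reactants: 15 selanyl keto acid
Product: 17 selanyl lactone, via hydroxy acid 16 (not isolated)
Conditions: NaBH4, MeOH, −40 °C (on the sodium carboxylate of 15); dilute citric acid; then 1-ethyl-3-(3-dimethylaminopropyl)carbodiimide hydrochloride, 4-(dimethylamino)pyridine, CH2Cl2, rt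
Reagents that add atoms: none
Why: Hydride reduction in which the small borohydride should approach the C12 ketone from the face opposite the bulky C10 substituent on C9, giving the alcohol cis to C10, followed by carbodiimide lactonisation that only this epimer can undergo and that locks ring C with the C9–C10 and C12–O bonds diaxial.

Step 11
Reactants: 17 selanyl lactone
Product: 19 ethynyl lactone, via silylalkyne lactone 18 (not isolated)
Conditions: PhSO2C≡CSiMe3, (Bu3Sn)2, hν, benzene, 80 °C; then Bu4NF, AcOH, THF, 0 °C
Reagents that add atoms: phenyl 2-(trimethylsilyl)ethynyl sulfone, C[Si](C)(C)C#CS(=O)(=O)c1ccccc1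
Why: Radical alkynylation by addition–fragmentation on an alkynyl sulfone, in which the C13 radical released from the selenide is trapped axially, anti to the neighbouring axial C12–O bond and away from the lactone bridge, so the alkyne ends trans to O12; buffered fluoride then removes the C-silyl group.

Step 12
Reactants: 19 ethynyl lactone
Product: 20 lactone aldehyde
Conditions: pyridinium p-toluenesulfonate, acetone/H2O, 50 °C
Reagents that add atoms: water, O
Why: Mild acid-catalysed acetal hydrolysis frees the C6 aldehyde, and C5 keeps its equatorial formyl group because the axial alternative would be syn-diaxial to the C3 silyloxy group.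

Step 13
Reactants: 20 lactone aldehyde
Product: 21 methoxy carbinol
Conditions: Bu3SnCH2OMe, n-BuLi, THF, −78 °C; then 20 (reagent in excess to cover the alkyne C–H), −78 °C; aq. NH4Cl
Reagents that add atoms: tributyl(methoxymethyl)stannane, COC[Sn](CCCC)(CCCC)CCCC
Why: Tin–lithium exchange gives (methoxymethyl)lithium, whose 1,2-addition to the aldehyde should be much faster than attack on the hindered lactone or ester; the carbinol configuration is irrelevant because it is oxidised next.

Step 14
Reactants: 21 methoxy carbinol
Product: 22 methoxymethyl ketone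
Conditions: Dess–Martin periodinane, NaHCO3, CH2Cl2, rt
Reagents that add atoms: none
Why: Dess–Martin oxidation of the secondary alcohol gives the α-methoxy ketone under neutral conditions.

Step 15
Reactants: 22 methoxymethyl ketone
Product: 23 enol triflate
Conditions: KN(SiMe3)2 (1.05 equiv), THF, −78 °C; then PhNTf2
Reagents that add atoms: N-phenylbis(trifluoromethanesulfonimide), O=S(=O)(N(c1ccccc1)S(=O)(=O)C(F)(F)F)C(F)(F)F
Why: Kinetic enolisation should occur at the unhindered, alkoxy-activated C7 methylene and not at the tertiary C5–H, and O-triflation of the enolate gives the enol triflate that carries C7 at the aldehyde oxidation level.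

Step 16
Reactants: 23 enol triflate
Product: 26 tetracyclic enol ether, via alkylpalladium triflate 24 (not isolated), via alkenylpalladium triflate 25 (not isolated)
Conditions: Pd(OAc)2 (10 mol %), PPh3 (20 mol %), HCO2Na, Bu4NCl, DMF, 80 °C
Reagents that add atoms: none
Why: Zerovalent palladium inserts into the C6–O triflate bond and the alkenylpalladium adds syn across the C8=C15 methylene to give alkylpalladium 24, which has no β-hydrogen and therefore adds syn to the C13 ethynyl group to give alkenylpalladium 25; formate then transfers hydride (loss of CO2) and reductive elimination releases 26. The closest known reaction type is the domino Heck cyclisation relayed through a neopentylpalladium intermediate with reductive formate termination. Ring B closes 5-exo-trig (C6–C8) and ring D closes 5-exo-dig (C15–C16). The only new stereocentre, C8, is fixed by the C9–C10–C5 tether: C6 can reach only the face of ring C that already carries C10, so rings B and C become cis-fused and the C15–palladium arm lies on the opposite face, the one bearing the alkyne. The step needs exo insertion at the substituted alkene carbon and alkyne insertion ahead of hydride capture or 3-exo return; the first is the normal preference of intramolecular carbopalladation and the second is secured by the lactone, which holds the C13 ethynyl group and the C8 arm 1,3-diaxial.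

Step 17
Reactants: 26 tetracyclic enol ether
Product: 27 hydroxy aldehyde
Conditions: 48% aq. HF, MeCN, 0 °C to rt; then 1,8-diazabicyclo[5.4.0]undec-7-ene (0.2 equiv), CH2Cl2, rt
Reagents that add atoms: water, O
Why: Acid hydrolysis of the methyl enol ether frees the C7 aldehyde and the same medium cleaves the silyl ether, after which base equilibration at C6 should leave the formyl group trans to C4 on ring B, the more stable epimer and the one of the target.

Step 18
Reactants: 27 hydroxy aldehyde
Product: 28 monoacid
Conditions: NaClO2, NaH2PO4, 2-methyl-2-butene, t-BuOH/H2O, 0 °C to rt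
Reagents that add atoms: sodium chlorite, [Na+].[O-]Cl=O
Why: Pinnick oxidation takes the C7 aldehyde to the acid and leaves the alkene, the lactone and the secondary alcohol alone.

Step 19
Reactants: 28 monoacid
Product: 29 diacid lactone
Conditions: LiSPr, HMPA, rt; then dilute aq. HCl
Reagents that add atoms: none
Why: Thiolate SN2 demethylation cleaves the hindered axial C19 methyl ester at the methyl carbon, where acyl substitution at the neopentyl carbonyl would fail; no stereocentre is touched.

Step 20
Reactants: 29 diacid lactone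
Product: 30 target (CNP0218328.1)
Conditions: i-Bu2AlH (5 equiv), THF, −78 °C; then dilute aq. HCl, 0 °C
Reagents that add atoms: none
Why: Partial reduction of the lactone by the aluminium hydride should stop at the aluminium hemiacetal at low temperature, the two acids being masked in the flask as unreactive aluminium carboxylates, and work-up releases the 12-hydroxy 20-aldehyde.

**Compound list**

1 | 4-methoxybenzyl alcohol | COc1ccc(CO)cc1 | starting material
2 | (4-methoxycyclohexa-1,4-dien-1-yl)methanol | COC1=CCC(CO)=CC1 | intermediate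
3 | methyl 5-methoxy-3-oxopentanoate | COCCC(=O)CC(=O)OC | starting material
4 | (E)-4,4-dimethoxybut-2-enal | COC(OC)/C=C/C=O | starting material
5 | methyl (3S)-3-(dimethoxymethyl)-2-(3-methoxypropanoyl)-5-oxopentanoate (C2 epimers) | COCCC(=O)C(C(=O)OC)[C@@H](C(OC)OC)CC=O | intermediate
6 | methyl (3S)-2-acryloyl-3-(dimethoxymethyl)-5-oxopentanoate | C=CC(=O)C(C(=O)OC)[C@@H](C(OC)OC)CC=O | intermediate (not isolated)
7 | methyl (2S,3R)-2-(dimethoxymethyl)-3-formyl-6-oxocyclohexane-1-carboxylate (C1 enolisable) | O=C[C@@H]1CCC(=O)C(C(=O)OC)[C@H]1C(OC)OC | intermediate (not isolated)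
8 | methyl (1S,2S,3R)-2-(dimethoxymethyl)-3-formyl-1-methyl-6-oxocyclohexane-1-carboxylate | O=C[C@@H]1CCC(=O)[C@@](C)(C(=O)OC)[C@H]1C(OC)OC | intermediate
9 | (1R,2S,3S)-2-(dimethoxymethyl)-3-(methoxycarbonyl)-3-methyl-4-oxocyclohexane-1-carboxylic acid | OC(=O)[C@@H]1CCC(=O)[C@@](C)(C(=O)OC)[C@H]1C(OC)OC | intermediate
10 | 1-[(4-methoxycyclohexa-1,4-dien-1-yl)methyl] 3-methyl (1R,2S,3S)-2-(dimethoxymethyl)-3-methyl-4-oxocyclohexane-1,3-dicarboxylate | COC1=CCC(COC(=O)[C@@H]2CCC(=O)[C@@](C)(C(=O)OC)[C@H]2C(OC)OC)=CC1 | intermediate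
11 | 1-[(4-methoxycyclohexa-1,4-dien-1-yl)methyl] 3-methyl (1R,2S,3S,4S)-2-(dimethoxymethyl)-4-hydroxy-3-methylcyclohexane-1,3-dicarboxylate | COC1=CCC(COC(=O)[C@@H]2CC[C@H](O)[C@@](C)(C(=O)OC)[C@H]2C(OC)OC)=CC1 | intermediate
12 | 1-[(4-methoxycyclohexa-1,4-dien-1-yl)methyl] 3-methyl (1R,2S,3S,4S)-4-[(tert-butyldimethylsilyl)oxy]-2-(dimethoxymethyl)-3-methylcyclohexane-1,3-dicarboxylate | COC1=CCC(COC(=O)[C@@H]2CC[C@H](O[Si](C)(C)C(C)(C)C)[C@@](C)(C(=O)OC)[C@H]2C(OC)OC)=CC1 | intermediate
13 | trimethylsilyl ketene acetal of 12 (exocyclic C10=C20; trimethylsilyloxy cis to C5, dienylmethoxy cis to C1) | COC1=CCC(CO/C(O[Si](C)(C)C)=C2\CC[C@H](O[Si](C)(C)C(C)(C)C)[C@@](C)(C(=O)OC)[C@H]2C(OC)OC)=CC1 | intermediate (not isolated)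
14 | 4-[(tert-butyldimethylsilyl)oxy]-2-(dimethoxymethyl)-3-(methoxycarbonyl)-1-(3-methoxy-6-methylidenecyclohex-3-en-1-yl)-3-methylcyclohexane-1-carboxylic acid; C3, C4, C5, C9, C10 as in the target | C=C1CC=C(OC)C[C@H]1[C@]2(C(=O)O)CC[C@H](O[Si](C)(C)C(C)(C)C)[C@@](C)(C(=O)OC)[C@H]2C(OC)OC | intermediate
15 | analogue of 14 with ring C as 2-methylidene-5-oxo-4-(phenylselanyl)cyclohexyl (12-ketone, 13-selanyl, C13 epimers) | C=C1CC([Se]c2ccccc2)C(=O)C[C@H]1[C@]3(C(=O)O)CC[C@H](O[Si](C)(C)C(C)(C)C)[C@@](C)(C(=O)OC)[C@H]3C(OC)OC | intermediate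
16 | 12-hydroxy acid from 15, hydroxyl cis to C10 on ring C | C=C1CC([Se]c2ccccc2)[C@@H](O)C[C@H]1[C@]3(C(=O)O)CC[C@H](O[Si](C)(C)C(C)(C)C)[C@@](C)(C(=O)OC)[C@H]3C(OC)OC | intermediate (not isolated)
17 | 20,12-lactone of 16 (2-oxabicyclo[3.3.1]nonan-3-one spiro-linked to ring A at C10; 8-methylidene, 13-phenylselanyl) | C=C1CC([Se]c2ccccc2)[C@@H]3C[C@H]1[C@]4(C(=O)O3)CC[C@H](O[Si](C)(C)C(C)(C)C)[C@@](C)(C(=O)OC)[C@H]4C(OC)OC | intermediate
18 | 13-[(trimethylsilyl)ethynyl] lactone, alkynyl group axial and trans to O12 | C=C1C[C@H](C#C[Si](C)(C)C)[C@@H]2C[C@H]1[C@]3(C(=O)O2)CC[C@H](O[Si](C)(C)C(C)(C)C)[C@@](C)(C(=O)OC)[C@H]3C(OC)OC | intermediate (not isolated)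
19 | 13-ethynyl lactone (C5 dimethoxymethyl, 3-silyl ether, 19-methyl ester) | C=C1C[C@H](C#C)[C@@H]2C[C@H]1[C@]3(C(=O)O2)CC[C@H](O[Si](C)(C)C(C)(C)C)[C@@](C)(C(=O)OC)[C@H]3C(OC)OC | intermediate
20 | 13-ethynyl lactone with formyl at C5 | C=C1C[C@H](C#C)[C@@H]2C[C@H]1[C@]3(C(=O)O2)CC[C@H](O[Si](C)(C)C(C)(C)C)[C@@](C)(C(=O)OC)[C@H]3C=O | intermediate
21 | 13-ethynyl lactone with 1-hydroxy-2-methoxyethyl at C5 (carbinol epimers) | C=C1C[C@H](C#C)[C@@H]2C[C@H]1[C@]3(C(=O)O2)CC[C@H](O[Si](C)(C)C(C)(C)C)[C@@](C)(C(=O)OC)[C@H]3C(O)COC | intermediate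
22 | 13-ethynyl lactone with methoxyacetyl at C5 | C=C1C[C@H](C#C)[C@@H]2C[C@H]1[C@]3(C(=O)O2)CC[C@H](O[Si](C)(C)C(C)(C)C)[C@@](C)(C(=O)OC)[C@H]3C(=O)COC | intermediate
23 | 13-ethynyl lactone with (Z)-2-methoxy-1-(trifluoromethanesulfonyloxy)ethenyl at C5 | C=C1C[C@H](C#C)[C@@H]2C[C@H]1[C@]3(C(=O)O2)CC[C@H](O[Si](C)(C)C(C)(C)C)[C@@](C)(C(=O)OC)[C@H]3/C(OS(=O)(=O)C(F)(F)F)=C/OC | intermediate
24 | alkylpalladium triflate: ring B closed, quaternary C8 bearing CH2–Pd on the face of the 13-ethynyl group (phosphines omitted) | FC(F)(F)S(=O)(=O)O[Pd]C[C@]12C[C@H](C#C)[C@@H]3C[C@H]1[C@]4(C(=O)O3)CC[C@H](O[Si](C)(C)C(C)(C)C)[C@@](C)(C(=O)OC)[C@H]4/C2=C/OC | intermediate (not isolated)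
25 | alkenylpalladium triflate: ring D closed, C16=C17H–Pd with palladium cis to C15 (phosphines omitted) | FC(F)(F)S(=O)(=O)O[Pd]/C=C1\C[C@]23C[C@H]1[C@@H]4C[C@H]2[C@]5(C(=O)O4)CC[C@H](O[Si](C)(C)C(C)(C)C)[C@@](C)(C(=O)OC)[C@H]5/C3=C/OC | intermediate (not isolated)
26 | gibberellane enol ether: 7-methoxy-6(7)-ene, 16(17)-ene, 20,12-lactone, 3-silyl ether, 19-methyl ester | C=C1C[C@]23C[C@H]1[C@@H]4C[C@H]2[C@]5(C(=O)O4)CC[C@H](O[Si](C)(C)C(C)(C)C)[C@@](C)(C(=O)OC)[C@H]5/C3=C/OC | intermediate
27 | 3-hydroxy 7-aldehyde, 19-methyl ester, 20,12-lactone, 16-ene; C6 as in the target | C=C1C[C@]23C[C@H]1[C@@H]4C[C@H]2[C@]5(C(=O)O4)CC[C@H](O)[C@@](C)(C(=O)OC)[C@H]5[C@@H]3C=O | intermediate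
28 | 3-hydroxy 7-carboxylic acid, 19-methyl ester, 20,12-lactone | C=C1C[C@]23C[C@H]1[C@@H]4C[C@H]2[C@]5(C(=O)O4)CC[C@H](O)[C@@](C)(C(=O)OC)[C@H]5[C@@H]3C(=O)O | intermediate
29 | 3-hydroxy 7,19-dicarboxylic acid 20,12-lactone | C=C1C[C@]23C[C@H]1[C@@H]4C[C@H]2[C@]5(C(=O)O4)CC[C@H](O)[C@@](C)(C(=O)O)[C@H]5[C@@H]3C(=O)O | intermediate
30 | CNP0218328.1: 3,12-dihydroxy-20-oxogibberell-16-ene-7,19-dioic acid | C=C1C[C@]23C[C@H]1[C@@H](O)C[C@H]2[C@]1(C=O)CC[C@H](O)[C@@](C)(C(=O)O)[C@H]1[C@@H]3C(=O)O | target

**Step count.** Total: 20 steps. Longest linear sequence: 19 steps (steps 2 to 20); step 1 supplies the ring C alcohol 2.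

**Steps most likely to fail**

Step 16. The neopentylpalladium intermediate may be reduced by formate before it reaches the alkyne, leaving a C15 methyl group, or it may return by 3-exo closure onto the enol ether and expand the ring. The fallback separates the two ring closures and closes ring D through a radical. Setting out from 23, carbopalladation with carbon–iodine reductive elimination (Pd(P(t-Bu)3)2 cat., KI, toluene, 100 °C) should close ring B only and give the neopentyl iodide F1. Bu3SnH with azobis(isobutyronitrile) in benzene at 80 °C then generates the C15 radical, which attacks C16 5-exo-dig and brings the route back at 26.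

Step 10. Hydride may be delivered to the other face of the C12 ketone, for instance from boron bound to the carboxylate, which leaves an epimer that cannot lactonise. The fallback uses that epimer. Setting out from 15, reduction under conditions chosen for internal delivery (NaBH(OAc)3, AcOH/MeCN) should give the 12-epimeric hydroxy acid F2. Intramolecular Mitsunobu esterification (PPh3, diisopropyl azodicarboxylate, toluene) then closes the lactone with inversion at C12 and returns to 17.

Step 20. Reduction may run past the lactol stage, or the aluminium carboxylates may be attacked or aggregate so that the lactone is left behind. The fallback opens the lactone first. Setting out from 29, aminolysis with MeNH(OMe)·HCl and AlMe3 (CH2Cl2, 0 °C to rt) should give the hydroxy Weinreb amide F3, whose reduction with i-Bu2AlH at −78 °C stops at the chelated aldehyde stage and arrives at 30 on work-up.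

Further compounds
F1 | step 16 | neopentyl iodide: compound 24 with iodine in place of the palladium triflate group | IC[C@]12C[C@H](C#C)[C@@H]3C[C@H]1[C@]4(C(=O)O3)CC[C@H](O[Si](C)(C)C(C)(C)C)[C@@](C)(C(=O)OC)[C@H]4/C2=C/OC
F2 | step 10 | 12-epimer of hydroxy acid 16 (hydroxyl trans to C10 on ring C) | C=C1CC([Se]c2ccccc2)[C@H](O)C[C@H]1[C@]3(C(=O)O)CC[C@H](O[Si](C)(C)C(C)(C)C)[C@@](C)(C(=O)OC)[C@H]3C(OC)OC
F3 | step 20 | 3,12-dihydroxy 7,19-diacid with C20 as N-methoxy-N-methylcarboxamide | C=C1C[C@]23C[C@H]1[C@@H](O)C[C@H]2[C@]1(C(=O)N(C)OC)CC[C@H](O)[C@@](C)(C(=O)O)[C@H]1[C@@H]3C(=O)O
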